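**Retrosynthetic overview**
1. Target ⇐ removal of three aryl silyl ethers ⇐ flavanone whose ring C is closed by O1–C2 bond formation: a catalyst-controlled 6-endo oxa-Michael addition of the C2′ phenol of a 2′-hydroxy-6′-methoxychalcone (sets C2).
2. That chalcone ⇐ ring-A aryllithium (directed ortho-metalation between an acetal ether and OMe) + 4-silyloxycinnamoyl Weinreb amide.
3. Side arm ⇐ CBS reduction of the aryl ketone (sets C1″) ⇐ Rh-catalysed asymmetric conjugate addition of an (E)-alkenylboronic acid (sets C3″) to a chalcone made from 2′,6′-dihydroxy-4′-methoxyacetophenone.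
4. Alkenylboronic acid ⇐ alkyne hydroboration ⇐ (S)-homopropargylic alcohol from asymmetric propargylation of a 3-arylpropanal (sets C7″).
5. Ring order: ring A and the three phenol rings are bought; the pyranone ring C is the only ring made, in step 12.

Notation: flavanone numbering for the core; the C8 side chain is C1″–C9″ counted from ring A. TBS = tert-butyldimethylsilyl, TES = triethylsilyl, EE = 1-ethoxyethyl.

Assumption: the sense of induction of each chiral catalyst is assigned by analogy with its closest simple model, and the mirror-image or pseudoenantiomeric catalyst is used unchanged if a model run shows the opposite sense; the EE acetal carbons are stereochemically undefined mixtures, which is without consequence.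

**Route**

Step 1
Reactants: 1 tert-butyl(4-iodophenoxy)dimethylsilane; 2 allyl alcohol
Product: 3 3-[4-(TBS-oxy)phenyl]propanal
Conditions: Pd(OAc)2 (2 mol%), Bu4NCl, NaHCO3, DMF, 40 °C
Reagents that add atoms: none
Why: Heck arylation of allyl alcohol under Jeffery conditions, where β-hydride elimination toward the carbinol carbon and enol–aldehyde tautomerism give the 3-arylpropanal directly; no stereocenter.

Step 2
Reactants: 3 3-[4-(TBS-oxy)phenyl]propanal; 4 allenyltributylstannane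
Product: 5 (3S)-1-[4-(TBS-oxy)phenyl]hex-5-yn-3-ol
Conditions: (R)-BINOL (20 mol%), Ti(OiPr)4 (10 mol%), 4 Å MS, CH2Cl2, −20 °C; aq NaHCO3
Reagents that add atoms: none
Why: Keck asymmetric propargylation, in which the BINOL–Ti(OiPr)4 Lewis acid activates the aldehyde and the allenylstannane adds SE2′ to one face, setting C7″ as S ((R)-BINOL by analogy with Keck allylation of unbranched aliphatic aldehydes).

Step 3
Reactants: 5 (3S)-1-[4-(TBS-oxy)phenyl]hex-5-yn-3-ol
Product: 6 (3S)-1-[4-(TBS-oxy)phenyl]-3-(TES-oxy)hex-5-yne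
Conditions: Et3SiCl, imidazole, DMF, 0 °C
Reagents that add atoms: chlorotriethylsilane, CC[Si](Cl)(CC)CC
Why: Standard silylation of the secondary alcohol, which keeps the later organolithium step free of a second alkoxide and is removed together with the acetals in step 11.

Step 4
Reactants: 6 (3S)-1-[4-(TBS-oxy)phenyl]-3-(TES-oxy)hex-5-yne
Product: 8 [(1E,4S)-6-[4-(TBS-oxy)phenyl]-4-(TES-oxy)hex-1-en-1-yl]boronic acid, via alkenylcatecholborane 7 (not isolated)
Conditions: catecholborane (neat), 70 °C; then H2O, 23 °C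
Reagents that add atoms: catecholborane, B1Oc2ccccc2O1; water, O
Why: Uncatalysed syn, anti-Markovnikov hydroboration of the terminal alkyne followed by hydrolysis gives only the (E)-alkenylboronic acid; no new stereocenter.

Step 5
Reactants: 9 2′,6′-dihydroxy-4′-methoxyacetophenone
Product: 10 2′,6′-bis(1-ethoxyethoxy)-4′-methoxyacetophenone
Conditions: NaH, CH3CHClOEt, DMF, 0 → 23 °C
Reagents that add atoms: 1-chloroethyl ethyl ether, CCOC(C)Cl
Why: Williamson-type O-alkylation of both chelated phenoxides with the α-chloro ether gives acetal ethers that are stable to base and organolithiums, later act as ortho-directing groups and leave under very mild acid.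

Step 6
Reactants: 10 2′,6′-bis(1-ethoxyethoxy)-4′-methoxyacetophenone; 11 4-(TBS-oxy)benzaldehyde
Product: 14 (2E)-1-[2,6-bis(1-ethoxyethoxy)-4-methoxyphenyl]-3-[4-(TBS-oxy)phenyl]prop-2-en-1-one, via lithium aldolate 12 (not isolated), via mesylate 13 (not isolated)
Conditions: LiN(SiMe3)2, THF, −78 °C; 11; then MsCl, Et3N, −78 → 23 °C
Reagents that add atoms: none
Why: Directed aldol addition of the lithium enolate followed by mesylation and E1cB elimination is a hydroxide-free Claisen–Schmidt condensation that spares the aryl silyl ether and gives the (E)-chalcone.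

Step 7
Reactants: 14 (E)-chalcone of ring A; 8 (E)-alkenylboronic acid
Product: 15 (3R,4E,7S)-1-[2,6-bis(1-ethoxyethoxy)-4-methoxyphenyl]-3,9-bis[4-(TBS-oxy)phenyl]-7-(TES-oxy)non-4-en-1-one
Conditions: [Rh(OH)((S)-BINAP)]2 (3 mol%), dioxane/H2O (10:1), 40 °C
Reagents that add atoms: none
Why: Hayashi–Miyaura rhodium-catalysed asymmetric 1,4-addition transfers the alkenyl group with retention of its (E) geometry to the β-carbon on the enone face selected by (S)-BINAP, setting C3″ as R (sense from the (S)-BINAP/acyclic (E)-enone model).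

Step 8
Reactants: 15 β-aryl-β-alkenyl ketone
Product: 16 (1S,3R,4E,7S)-1-[2,6-bis(1-ethoxyethoxy)-4-methoxyphenyl]-3,9-bis[4-(TBS-oxy)phenyl]-7-(TES-oxy)non-4-en-1-ol
Conditions: (R)-2-methyl-CBS-oxazaborolidine (0.5 equiv), catecholborane, toluene, −78 → −20 °C; then pH 7 buffer
Reagents that add atoms: none
Why: Corey–Bakshi–Shibata reduction in which the twisted di-ortho-substituted aryl group is the large substituent, so the (R)-catalyst gives the (S)-carbinol at C1″, and catecholborane is used because it does not hydroborate the C4″=C5″ alkene at these temperatures.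

Step 9
Reactants: 11 4-(TBS-oxy)benzaldehyde; 17 diethyl {2-[methoxy(methyl)amino]-2-oxoethyl}phosphonate
Product: 18 (2E)-3-[4-(TBS-oxy)phenyl]-N-methoxy-N-methylprop-2-enamide
Conditions: NaH, THF, 0 → 23 °C
Reagents that add atoms: none
Why: Horner–Wadsworth–Emmons olefination of the stabilised phosphonate anion gives the (E)-configured Weinreb cinnamamide.

Step 10
Reactants: 16 ring-A benzylic alcohol; 18 Weinreb cinnamamide
Product: 20 (2E)-1-{2,4-bis(1-ethoxyethoxy)-3-[(1S,3R,4E,7S)-3,9-bis[4-(TBS-oxy)phenyl]-1-hydroxy-7-(TES-oxy)non-4-en-1-yl]-6-methoxyphenyl}-3-[4-(TBS-oxy)phenyl]prop-2-en-1-one, via dilithio species 19 (not isolated)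
Conditions: n-BuLi (2.3 equiv), THF, −20 → 0 °C; 18, −78 → −20 °C; then H2O
Reagents that add atoms: none
Why: Directed ortho-metalation removes, after alkoxide formation, the only kind of ring-A hydrogen (two equivalent positions, each between an acetal ether and the methoxy group), and the aryllithium acylates the Weinreb amide (Weinreb ketone synthesis) to give the chalcone when the chelated adduct collapses on work-up.

Step 11
Reactants: 20 protected chalcone
Product: 21 (2E)-1-{3-[(1S,3R,4E,7S)-3,9-bis[4-(TBS-oxy)phenyl]-1,7-dihydroxynon-4-en-1-yl]-2,4-dihydroxy-6-methoxyphenyl}-3-[4-(TBS-oxy)phenyl]prop-2-en-1-one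
Conditions: pyridinium p-toluenesulfonate (0.3 equiv), MeOH/THF, 0 → 23 °C
Reagents that add atoms: none
Why: Mild acid-catalysed transacetalisation and silyl-ether methanolysis remove both phenolic acetals and the TES ether, while the aryl TBS ethers, the chalcone and the benzylic alcohol are expected to survive and no stereocenter is touched.

Step 12
Reactants: 21 2′-hydroxy-6′-methoxychalcone
Product: 22 (2S)-8-[(1S,3R,4E,7S)-3,9-bis[4-(TBS-oxy)phenyl]-1,7-dihydroxynon-4-en-1-yl]-2-[4-(TBS-oxy)phenyl]-7-hydroxy-5-methoxy-2,3-dihydro-4H-chromen-4-one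
Conditions: 9-amino(9-deoxy)epi-quinidine-derived N-[3,5-bis(trifluoromethyl)phenyl]squaramide (10 mol%), toluene/CH2Cl2, −20 °C
Reagents that add atoms: none
Why: Proposed new method: a bifunctional cinchona squaramide closes an unactivated 2′-hydroxychalcone under kinetic control, the quinuclidine nitrogen taking the proton of the C2′ phenol while the squaramide N–H pair binds the enone carbonyl, so that the phenoxide adds 6-endo to one face of the β-carbon and sets C2 as S; the 6′-methoxy group twists the chalcone out of plane, which makes closure strongly downhill and, with a weak amine at −20 °C, not reversed (reversal is what has limited selectivity with the parent chalcone); the closest known reactions are the bifunctional thiourea-catalysed intramolecular oxa-Michael addition of β-ketoester-activated alkylidene phenols to flavanones and the cinchona ion-pair catalysis of the parent 2′-hydroxychalcone–flavanone isomerisation.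

Step 13
Reactants: 22 tris-TBS flavanone
Product: 23 (2S)-8-[(1S,3R,4E,7S)-1,7-dihydroxy-3,9-bis(4-hydroxyphenyl)non-4-en-1-yl]-7-hydroxy-2-(4-hydroxyphenyl)-5-methoxy-2,3-dihydro-4H-chromen-4-one
Conditions: Bu4NF, AcOH (1:1.1), THF, 0 °C
Reagents that add atoms: none
Why: Fluoride cleavage of the three aryl silyl ethers, buffered with acetic acid so that no free phenoxide can open or epimerise the flavanone.

**Compound list**
1 | tert-butyl(4-iodophenoxy)dimethylsilane | CC(C)(C)[Si](C)(C)Oc1ccc(I)cc1 | starting material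
2 | allyl alcohol | C=CCO | starting material
3 | 3-[4-(TBS-oxy)phenyl]propanal | O=CCCc1ccc(O[Si](C)(C)C(C)(C)C)cc1 | intermediate
4 | allenyltributylstannane | C=C=C[Sn](CCCC)(CCCC)CCCC | starting material
5 | (3S)-1-[4-(TBS-oxy)phenyl]hex-5-yn-3-ol | C#CC[C@@H](O)CCc1ccc(O[Si](C)(C)C(C)(C)C)cc1 | intermediate
6 | (3S)-1-[4-(TBS-oxy)phenyl]-3-(TES-oxy)hex-5-yne | C#CC[C@@H](O[Si](CC)(CC)CC)CCc1ccc(O[Si](C)(C)C(C)(C)C)cc1 | intermediate
7 | 2-[(1E,4S)-6-[4-(TBS-oxy)phenyl]-4-(TES-oxy)hex-1-en-1-yl]-1,3,2-benzodioxaborole (not isolated) | c1ccc2OB(/C=C/C[C@@H](O[Si](CC)(CC)CC)CCc3ccc(O[Si](C)(C)C(C)(C)C)cc3)Oc2c1 | intermediate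
8 | [(1E,4S)-6-[4-(TBS-oxy)phenyl]-4-(TES-oxy)hex-1-en-1-yl]boronic acid | OB(O)/C=C/C[C@@H](O[Si](CC)(CC)CC)CCc1ccc(O[Si](C)(C)C(C)(C)C)cc1 | intermediate
9 | 2′,6′-dihydroxy-4′-methoxyacetophenone | CC(=O)c1c(O)cc(OC)cc1O | starting material
10 | 2′,6′-bis(1-ethoxyethoxy)-4′-methoxyacetophenone | CC(=O)c1c(OC(C)OCC)cc(OC)cc1OC(C)OCC | intermediate
11 | 4-(TBS-oxy)benzaldehyde | O=Cc1ccc(O[Si](C)(C)C(C)(C)C)cc1 | starting material
12 | lithium aldolate of 10 and 11 (not isolated) | [Li+].[O-]C(CC(=O)c1c(OC(C)OCC)cc(OC)cc1OC(C)OCC)c1ccc(O[Si](C)(C)C(C)(C)C)cc1 | intermediate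
13 | β-mesyloxy ketone (not isolated) | CS(=O)(=O)OC(CC(=O)c1c(OC(C)OCC)cc(OC)cc1OC(C)OCC)c1ccc(O[Si](C)(C)C(C)(C)C)cc1 | intermediate
14 | (2E)-1-[2,6-bis(1-ethoxyethoxy)-4-methoxyphenyl]-3-[4-(TBS-oxy)phenyl]prop-2-en-1-one | O=C(/C=C/c1ccc(O[Si](C)(C)C(C)(C)C)cc1)c1c(OC(C)OCC)cc(OC)cc1OC(C)OCC | intermediate
15 | (3R,4E,7S)-1-[2,6-bis(1-ethoxyethoxy)-4-methoxyphenyl]-3,9-bis[4-(TBS-oxy)phenyl]-7-(TES-oxy)non-4-en-1-one | O=C(C[C@H](/C=C/C[C@@H](O[Si](CC)(CC)CC)CCc1ccc(O[Si](C)(C)C(C)(C)C)cc1)c1ccc(O[Si](C)(C)C(C)(C)C)cc1)c1c(OC(C)OCC)cc(OC)cc1OC(C)OCC | intermediate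
16 | (1S,3R,4E,7S)-1-[2,6-bis(1-ethoxyethoxy)-4-methoxyphenyl]-3,9-bis[4-(TBS-oxy)phenyl]-7-(TES-oxy)non-4-en-1-ol | COc1cc(OC(C)OCC)c([C@@H](O)C[C@H](/C=C/C[C@@H](O[Si](CC)(CC)CC)CCc2ccc(O[Si](C)(C)C(C)(C)C)cc2)c2ccc(O[Si](C)(C)C(C)(C)C)cc2)c(OC(C)OCC)c1 | intermediate
17 | diethyl {2-[methoxy(methyl)amino]-2-oxoethyl}phosphonate | CCOP(=O)(CC(=O)N(C)OC)OCC | starting material
18 | (2E)-3-[4-(TBS-oxy)phenyl]-N-methoxy-N-methylprop-2-enamide | CON(C)C(=O)/C=C/c1ccc(O[Si](C)(C)C(C)(C)C)cc1 | intermediate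
19 | dilithio species: lithium alkoxide of 16 lithiated on ring A between an EE ether and the methoxy group (not isolated) | COc1cc(OC(C)OCC)c([C@@H](O[Li])C[C@H](/C=C/C[C@@H](O[Si](CC)(CC)CC)CCc2ccc(O[Si](C)(C)C(C)(C)C)cc2)c2ccc(O[Si](C)(C)C(C)(C)C)cc2)c(OC(C)OCC)c1[Li] | intermediate
20 | (2E)-1-{2,4-bis(1-ethoxyethoxy)-3-[(1S,3R,4E,7S)-3,9-bis[4-(TBS-oxy)phenyl]-1-hydroxy-7-(TES-oxy)non-4-en-1-yl]-6-methoxyphenyl}-3-[4-(TBS-oxy)phenyl]prop-2-en-1-one | COc1cc(OC(C)OCC)c([C@@H](O)C[C@H](/C=C/C[C@@H](O[Si](CC)(CC)CC)CCc2ccc(O[Si](C)(C)C(C)(C)C)cc2)c2ccc(O[Si](C)(C)C(C)(C)C)cc2)c(OC(C)OCC)c1C(=O)/C=C/c1ccc(O[Si](C)(C)C(C)(C)C)cc1 | intermediate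
21 | (2E)-1-{3-[(1S,3R,4E,7S)-3,9-bis[4-(TBS-oxy)phenyl]-1,7-dihydroxynon-4-en-1-yl]-2,4-dihydroxy-6-methoxyphenyl}-3-[4-(TBS-oxy)phenyl]prop-2-en-1-one | COc1cc(O)c([C@@H](O)C[C@H](/C=C/C[C@@H](O)CCc2ccc(O[Si](C)(C)C(C)(C)C)cc2)c2ccc(O[Si](C)(C)C(C)(C)C)cc2)c(O)c1C(=O)/C=C/c1ccc(O[Si](C)(C)C(C)(C)C)cc1 | intermediate
22 | (2S)-8-[(1S,3R,4E,7S)-3,9-bis[4-(TBS-oxy)phenyl]-1,7-dihydroxynon-4-en-1-yl]-2-[4-(TBS-oxy)phenyl]-7-hydroxy-5-methoxy-2,3-dihydro-4H-chromen-4-one | COc1cc(O)c([C@@H](O)C[C@H](/C=C/C[C@@H](O)CCc2ccc(O[Si](C)(C)C(C)(C)C)cc2)c2ccc(O[Si](C)(C)C(C)(C)C)cc2)c2c1C(=O)C[C@@H](c1ccc(O[Si](C)(C)C(C)(C)C)cc1)O2 | intermediate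
23 | (2S)-8-[(1S,3R,4E,7S)-1,7-dihydroxy-3,9-bis(4-hydroxyphenyl)non-4-en-1-yl]-7-hydroxy-2-(4-hydroxyphenyl)-5-methoxy-2,3-dihydro-4H-chromen-4-one | COc1cc(O)c([C@@H](O)C[C@H](/C=C/C[C@@H](O)CCc2ccc(O)cc2)c2ccc(O)cc2)c2c1C(=O)C[C@@H](c1ccc(O)cc1)O2 | target

**Step count and risks**

Total step count: 13. Longest linear sequence: 10 steps (steps 1, 2, 3, 4, 7, 8, 10, 11, 12, 13).

Three steps most likely to fail:

Step 12 (the proposed new oxa-Michael cyclisation; risks are low facial selectivity or a sluggish reaction with two free ring-A phenols). The fallback sets out from 21. Cyclisation with an achiral tertiary amine (DABCO, MeCN, 40 °C), known chemistry for 2′-hydroxy-6′-methoxychalcones, gives 22 together with its C2 epimer, the (2R)-flavanone F1. The two are diastereomers and are separated by preparative HPLC. F1 is returned to the same amine conditions, where ring opening and re-closure restore the mixture, and is recycled. The route is rejoined at 22.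

Step 10 (directed ortho-metalation; risks are competing removal of the allylic-benzylic C3″ hydrogen and sluggish acylation of the dianion). The fallback sets out from 16. Electrophilic bromination (NBS, CH2Cl2, −78 °C) at the only free ring-A position gives the aryl bromide F2. Deprotonation of the alcohol with n-BuLi (1 equiv) and bromine–lithium exchange with t-BuLi (2 equiv) at −78 °C, where C–H removal cannot compete, give the same dilithio species 19. This is acylated with 18 as before, and the route is rejoined at 20.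

Step 8 (CBS reduction of a ketone flanked by two ortho acetal ethers; risks are low rate and low selectivity). The fallback sets out from 15. Unselective reduction with NaBH4 (MeOH/THF, 0 °C) gives 16 together with its C1″ epimer, the (1R)-alcohol F3. The epimers are diastereomers and are separated by chromatography on Et3N-buffered silica. F3 is oxidised back to 15 with Dess–Martin periodinane (NaHCO3, CH2Cl2) and recycled. The route is rejoined at 16.

Further compounds
F1 | step 12 | (2R)-8-[(1S,3R,4E,7S)-3,9-bis[4-(TBS-oxy)phenyl]-1,7-dihydroxynon-4-en-1-yl]-2-[4-(TBS-oxy)phenyl]-7-hydroxy-5-methoxy-2,3-dihydro-4H-chromen-4-one | COc1cc(O)c([C@@H](O)C[C@H](/C=C/C[C@@H](O)CCc2ccc(O[Si](C)(C)C(C)(C)C)cc2)c2ccc(O[Si](C)(C)C(C)(C)C)cc2)c2c1C(=O)C[C@H](c1ccc(O[Si](C)(C)C(C)(C)C)cc1)O2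
F2 | step 10 | (1S,3R,4E,7S)-1-[3-bromo-2,6-bis(1-ethoxyethoxy)-4-methoxyphenyl]-3,9-bis[4-(TBS-oxy)phenyl]-7-(TES-oxy)non-4-en-1-ol | COc1cc(OC(C)OCC)c([C@@H](O)C[C@H](/C=C/C[C@@H](O[Si](CC)(CC)CC)CCc2ccc(O[Si](C)(C)C(C)(C)C)cc2)c2ccc(O[Si](C)(C)C(C)(C)C)cc2)c(OC(C)OCC)c1Br
F3 | step 8 | (1R,3R,4E,7S)-1-[2,6-bis(1-ethoxyethoxy)-4-methoxyphenyl]-3,9-bis[4-(TBS-oxy)phenyl]-7-(TES-oxy)non-4-en-1-ol | COc1cc(OC(C)OCC)c([C@H](O)C[C@H](/C=C/C[C@@H](O[Si](CC)(CC)CC)CCc2ccc(O[Si](C)(C)C(C)(C)C)cc2)c2ccc(O[Si](C)(C)C(C)(C)C)cc2)c(OC(C)OCC)c1
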